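# Psidial A: total synthesis proposal via phloroglucinol–enoic acid chromanone annulation

## Analysis of the target

The target psidial A 25 is a tetracycle in which a gem-dimethylcyclobutane (C1, C9, C10, C11) is trans-fused to a nine-membered carbocycle (C1–C9), and that ring is trans-fused across C4–C5 to a dihydropyran built from C4, C5, C1′, two arene carbons and the ring oxygen. The arene is a 3,5-diformylphloroglucinol, C8 carries an exocyclic methylene and C1′ a phenyl group. The five stereocentres fall into two groups, of which C1/C9 are (1S,9R), the mirror image of the cyclobutane of natural (−)-β-caryophyllene, so that chiral pool cannot supply the terpene half. The contiguous triad is C4 (quaternary, O and CH3; S), C5 (R) and C1′ (R), with H-5 and H-1′ cis and the phenyl group cis to both the C4 methyl and C6. The two groups are insulated by C2/C3 and C6–C8, so their relationship can only be relayed through the conformation of the medium ring. Sensitive sites are the 1,1-disubstituted alkene next to the strained ring (acid gives a cyclobutylcarbinyl cation), the ionisable tertiary aryl ether at C4, the doubly benzylic C1′ and the two hydrogen-bonded aryl aldehydes. The difficulty lies in the nine-membered ring, the quaternary ether carbon, the stereochemical relay and the acid lability of the final compounds. The strategy rests on the pyran ring, in which C5 is flanked by the aryl–C1′ bond and the O–C4 bond: if C1′ is read as a carboxyl carbon on C5 and C4 as the methyl-bearing β-carbon, these are the two bonds formed when a phenol condenses with a β-methyl-α,β-unsaturated acid to a chroman-4-one, whose carbonyl at C1′ is then the handle for phenyl and hydrogen.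

## Retrosynthetic reasoning

**25 ⇒ 23.** The two aryl–CHO bonds are cut first. Aldehydes would not survive the organometallic and ylide steps, and the arene of 23 (two free phenols, one ether oxygen) is nucleophilic enough to be formylated twice at the end. The forward step must do this without touching the C8 alkene.

**23 ⇒ 22.** The C8=CH2 bond is cut to a ketone. The alkene cannot survive the acid needed to set C1′, so C8 is carried as a carbonyl and methylenated afterwards.

**22 ⇒ 21 ⇒ 20 ⇒ 19 ⇒ 18 ⇒ 17.** At C1′ the C–H and C–Ph bonds are cut back to the chromanone carbonyl of 17. Phenyl is added first and hydride second, because the hydride then enters a planar diaryl cation whose faces are differentiated by C4 and C5. This requires temporary masking of C8 in the ketal 18 and of the phenols in the bis-ether 19.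

**17 ⇒ 14 + 15.** Both pyran bonds, aryl–C1′ and O–C4, are cut in one move, giving the enoic acid 14 and phloroglucinol 15. This removes the whole arene as a symmetrical commodity and leaves a carbocyclic acid without the triad. The forward step must acylate 15 once, close the pyranone at the β-carbon and deliver the trans C4/C5 fusion in the correct sense.

**14 ⇒ 13 ⇒ 12 ⇒ 11 ⇒ 10.** The C4–CH3 bond is cut to the enol triflate 11 and then to the cyclic β-keto ester 10. This fixes the alkene position and the cis ring geometry through the enolate, and defers C9, which can be equilibrated to the trans fusion next to the C8 ketone.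

**10 ⇒ 9.** The nine-membered ring is opened at C5–C6. It is the only ring bond that is β to a ketone (C8) and attached to a 1,3-dicarbonyl carbon (C5), so it can be formed by a reversible, base-catalysed conjugate addition rather than an irreversible alkylation.

**9 ⇒ 8 ⇒ 7 ⇒ 6.** C7–C8 is cut back to the Weinreb amide function of 8 and 7 (vinyl addition in the forward sense), and C4–C5 is cut by a two-carbon homologation of the aldehyde 7 to the β-keto ester 8. Both arms are thereby reduced to a carboxyl and a formyl group on the cyclobutane of 6.

**6 ⇒ 5 ⇒ 4.** C8 and C4 are reconnected. The carboxyl and the 3-oxopropyl arm of 6 are the two ends of the cleaved enol double bond of the silyl enol ether 5. The six-membered ring of 4 therefore supplies C2–C4 and C8 with the two arms already differentiated.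

**4 (via 3) ⇒ 1 + 2.** The cyclobutane bonds C1–C11 and C9–C10 are cut, leading to cyclohexenone 1 and isobutylene 2. The forward [2+2] must set C1 absolutely; C9 is epimerisable and is corrected later.

## Alternatives that were turned down

Alternative 1: The cyclobutane is disconnected at C1–C9 and C10–C11. The trisubstituted alkene of a homoprenyl side chain, on a chroman that already holds C4, C5 and C1′, would be combined with an allenic ester under a chiral oxazaborolidine–AlBr3 Lewis acid, giving the alkylidenecyclobutane chroman A1.
- *For:* C1 is set in a thermal, catalyst-controlled step that can be directed to the unnatural (1S) series. The arene, phenyl group and triad are secured on a six-membered ring first. The enoate carbon of A1 is a latent exocyclic methylene.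
- *Against:* A1 is still open between C7 and C8, so the nine-membered ring would be closed last, by a simple ester enolate, on the most advanced intermediate. C9 must then be set by reducing the alkylidene trans to C1. The catalyst has to match a remote, flexible stereotriad, which itself needs a separate asymmetric sequence.
- *Comparison:* This plan is stronger on catalyst control of the cyclobutane and avoids photochemistry. The chosen plan instead has both strained carbocycles in place after seven steps on a C16 substrate, closes the medium ring early with a β-keto ester, and introduces the arene in one step as unprotected 15.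

Alternative 2: The pyranone is cut at C1′–C5 and C4 is taken from the chiral pool. A triazolium-derived carbene turns an aryl aldehyde group (C1′) into an acyl anion equivalent that adds to C5 of a tethered enoate (intramolecular Stetter reaction), giving the chromanone A2. The quaternary ether carbon C4 of A2 would come from (S)-linalool A3, whose carbinol carbon becomes the aryl ether carbon.
- *For:* C4 is never at risk, C5 is set by a chiral catalyst in a well-studied ring closure, and the conditions are mild.
- *Against:* The aryl ether of the tertiary allylic alcohol A3 is hard to make, because ionisation and elimination compete with O-arylation. A2 is a β-aryloxy ketone with an enolisable C5, set up for E1cB loss of phenoxide. A2 contains neither carbocycle, so the cyclobutane and the nine-membered ring would both follow, with a late medium-ring closure.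
- *Comparison:* This plan is stronger on the absolute configuration at C4 and on kinetic control at C5, where the chosen plan relies on an equilibrium. The chosen plan answers with a much shorter sequence and builds the rings from the hardest (four, nine) to the easiest (six).

Alternative 3: The nine-membered ring is cut at C5–C6. A chromanone enolate generated with Cs2CO3 adds through C5 to the terminal carbon C6 of a vinyl ketone group on the cyclobutane and gives the bis-MOM chromanone A4.
- *For:* It is convergent, and A4 is the bis-MOM ether of the tricyclic diketone 17, so the protected core is reached directly. The bond formed, C5–C6 by conjugate addition, is the same one the chosen route uses to close its carbocycle, so on this point the two are equal.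
- *Against:* The nucleophile is a simple ketone enolate, α-branched, next to quaternary C4 and with the aryloxy group β to it, so deprotonation opens the pyranone by E1cB as readily as it forms the C–C bond. The medium-ring closure is the last skeletal bond, creates C5 under kinetic control and must relate it to the distant cyclobutane. C4 must be made enantiopure separately and joined through C2–C3 to an enantiopure cyclobutane.
- *Comparison:* The chosen route makes the same bond from a β-keto ester (catalytic base, reversible, no stereochemical consequence, no β leaving group) at step 7, and leaves the pyranone to a six-membered closure.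

Key step: step 11

## Remarks on the chemistry

- Atoms are numbered as in caryophyllane (ring atoms C1–C11, C1′ the benzylic carbon); bicyclo[7.2.0]undecane names use the same locants.
- The trans fusion at C9 of the nine-membered C8 ketone and the C4/C5 configuration of 17 are assumed to be the thermodynamically preferred ones; the second assumption is the main risk of the route.
- The sense of induction of the photocycloaddition catalyst is not asserted; the antipode that gives (1S,6S)-4 is the one to be used.

## Route

Step 1
Reactants: 1 cyclohex-2-en-1-one; 2 isobutylene (2-methylpropene)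
Product: 4 (1S,6S)-7,7-dimethylbicyclo[4.2.0]octan-2-one (cis-fused), via trans-fused C1 epimer 3 (not isolated)
Conditions: 2 (excess), AlBr3-activated oxazaborolidine from α,α-diphenylprolinol and 2,4,6-trifluorophenylboronic acid (0.5 equiv, the antipode that leads to 4), CH2Cl2, hν 366 nm, −75 °C; then basic Al2O3, CH2Cl2, 20 °C
Reagents that add atoms: none
Why: Known enantioselective Lewis-acid-catalysed enone–alkene [2+2] photocycloaddition; the head-to-tail mode joins the CMe2 carbon to the enone β-carbon, and the boron-bound, face-shielded enone sets C6 (caryophyllane C1). The epimerisable α-centre is converged to the cis fusion on basic alumina, so any trans-fused 3 ends as 4.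

Step 2
Reactants: 4
Product: 5 (1S,6S)-7,7-dimethyl-2-(trimethylsilyloxy)bicyclo[4.2.0]oct-2-ene
Conditions: LiN(iPr)2, THF, −78 °C; Me3SiCl, −78 → 0 °C
Reagents that add atoms: chlorotrimethylsilane, C[Si](C)(C)Cl
Why: Kinetic enolisation occurs at the unhindered C3 methylene, not at the cyclobutane bridgehead, where an enolate would place a double bond at the ring fusion; O-silylation gives the silyl enol ether and no stereocentre is touched.

Step 3
Reactants: 5
Product: 6 (1S,2S)-3,3-dimethyl-2-(3-oxopropyl)cyclobutane-1-carboxylic acid
Conditions: O3, CH2Cl2–MeOH, −78 °C; Me2S, −78 → 20 °C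
Reagents that add atoms: ozone, [O-][O+]=O
Why: Ozonolysis of a silyl enol ether gives the silyl ester (acid after methanolysis) at the oxygenated carbon and the aldehyde at the other; the six-membered ring unfolds into the C8 carboxyl and the C2–C3–C4 arm with the cis-cyclobutane intact.

Step 4
Reactants: 6
Product: 7 (1S,2S)-N-methoxy-N,3,3-trimethyl-2-(3-oxopropyl)cyclobutane-1-carboxamide
Conditions: 1,1′-carbonyldiimidazole, CH2Cl2, 0 °C; MeNH(OMe), 20 °C
Reagents that add atoms: N,O-dimethylhydroxylamine, CNOC
Why: Weinreb amide formation through the acyl imidazolide; the aldehyde is left alone, since any hemiaminal with the secondary hydroxylamine reverts on work-up.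

Step 5
Reactants: 7
Product: 8 ethyl 5-{(1S,4S)-4-[methoxy(methyl)carbamoyl]-2,2-dimethylcyclobutyl}-3-oxopentanoate
Conditions: N2CHCO2Et, SnCl2 (10 mol %), CH2Cl2, 20 °C
Reagents that add atoms: ethyl diazoacetate, CCOC(=O)C=[N+]=[N-]
Why: Roskamp homologation: Lewis-acid-promoted addition of the diazo ester to the aldehyde, 1,2-hydride shift and loss of N2 give the β-keto ester (C4 ketone, C5, C1′); the amide is inert.

Step 6
Reactants: 8
Product: 9 ethyl 5-[(1S,4S)-4-acryloyl-2,2-dimethylcyclobutyl]-3-oxopentanoate
Conditions: CH2=CHMgBr (3.2 equiv), THF, −78 → −10 °C; inverse quench into cold 1 M HCl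
Reagents that add atoms: vinylmagnesium bromide, C=C[Mg]Br
Why: The first equivalent converts the β-keto ester into its magnesium enolate, which protects it; further reagent adds to the Weinreb amide to give the stable chelate (ketone synthesis from a Weinreb amide). The inverse acidic quench releases the vinyl ketone without conjugate addition of the liberated amine.

Step 7
Reactants: 9
Product: 10 ethyl (1S,9S)-11,11-dimethyl-4,8-dioxobicyclo[7.2.0]undecane-5-carboxylate (cis-fused; C5 epimers and enol)
Conditions: Cs2CO3 (0.3 equiv), MeCN, 40 °C, syringe-pump addition of 9 to a final 1 mM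
Reagents that add atoms: none
Why: Intramolecular Michael addition of the β-keto ester carbon C5 to the vinyl ketone terminus C6 closes the nine-membered ring; the addition is reversible, so oligomers can return to the monomeric ring at high dilution. The cis-1,2 arms of the cyclobutane hold the reacting ends on one face, and C5 is formed as a mixture of no consequence.

Step 8
Reactants: 10
Product: 11 ethyl (1S,9S,4Z)-11,11-dimethyl-8-oxo-4-(trifluoromethylsulfonyloxy)bicyclo[7.2.0]undec-4-ene-5-carboxylate
Conditions: NaH, Et2O, 0 °C; (CF3SO2)2O, −78 → 0 °C
Reagents that add atoms: trifluoromethanesulfonic anhydride, O=S(=O)(OS(=O)(=O)C(F)(F)F)C(F)(F)F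
Why: One equivalent of base deprotonates only the β-keto ester (far more acidic than the C8 ketone); O-triflation of the chelated enolate, which is necessarily cis within the nine-membered ring, gives the (Z)-enol triflate.

Step 9
Reactants: 11
Product: 12 ethyl (1S,9S,4E)-4,11,11-trimethyl-8-oxobicyclo[7.2.0]undec-4-ene-5-carboxylate
Conditions: MeZnCl (2 equiv), Pd(PPh3)4 (5 mol %), THF, 50 °C
Reagents that add atoms: methylzinc chloride, C[Zn]Cl
Why: Negishi coupling of the β-triflyloxy enoate proceeds with retention of alkene geometry and tolerates the free C8 ketone; it installs the C4 methyl on the cis ring alkene.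

Step 10
Reactants: 12
Product: 14 (1S,9R,4E)-4,11,11-trimethyl-8-oxobicyclo[7.2.0]undec-4-ene-5-carboxylic acid, via trans-fused ethyl ester 13 (not isolated)
Conditions: KOH, EtOH–H2O, 80 °C; then HCl to pH 2
Reagents that add atoms: potassium hydroxide, [K+].[OH-]
Why: C9, α to the C8 ketone, epimerises through the enolate to the trans ring fusion, which is expected to be the more stable one for a cyclobutane spanning a nine-membered ring; the hindered conjugated ester is then saponified.

Step 11
Reactants: 14; 15 phloroglucinol (benzene-1,3,5-triol)
Product: 17 (1S,4S,5S,9R)-trans-fused 5,7-dihydroxychroman-4-one in which chroman C2 (= C4, bearing CH3) and C3 (= C5) are ring atoms of the cyclobutane-fused cyclononan-8-one, via 2-acylphloroglucinol enone 16 (not isolated)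
Conditions: 15 (2 equiv), P2O5 in CH3SO3H (1:10 w/w), 70 °C
Reagents that add atoms: none
Why: The acid is activated as a mixed anhydride or acylium ion and C-acylates the threefold-symmetrical arene (Friedel–Crafts acylation, directly or by O-acylation and Fries shift), giving 16 and the aryl–C1′ bond. An ortho hydroxyl then adds to C4 of the protonated enone and the enol ketonises at C5; this closes the pyranone by a 6-endo-trig oxa-Michael addition and forms the O–C4 bond. The closest known reaction is the acid-mediated condensation of phloroglucinol with 3-methylbut-2-enoic acid or cyclohex-1-enecarboxylic acids to 2,2-disubstituted chroman-4-ones. C4 and C5 are both set under thermodynamic control, C5 by enolisation of the new ketone and C4 by reversible oxa-Michael addition. The trans fusion (C4 methyl cis to C6, ring bonds diequatorial on the pyranone) is expected, and its sense relative to C1/C9 is decided by the conformational bias that the trans-fused cyclobutane imposes on the nine-membered ring. The step needs mono-acylation (the first acyl group deactivates the arene), acylation in preference to condensation at the C8 ketone (hindered and reversible there), and no cation at C4. Because the conjugated acid is protonated on oxygen, no C4 cation forms and the medium ring and cyclobutane do not rearrange.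

Step 12
Reactants: 17
Product: 18 C8 ethylene ketal of 17
Conditions: HOCH2CH2OH, p-TsOH (cat.), benzene, reflux, Dean–Stark
Reagents that add atoms: ethane-1,2-diol, OCCO
Why: Acid-catalysed ketalisation is selective for the dialkyl ketone; the chromanone carbonyl is a vinylogous ester hydrogen-bonded to the 5-OH and does not ketalise.

Step 13
Reactants: 18
Product: 19 5,7-bis(methoxymethyl) ether of 18
Conditions: NaH, DMF, 0 °C; MeOCH2Cl, 0 → 20 °C
Reagents that add atoms: chloromethyl methyl ether, COCCl
Why: O-Alkylation of both phenoxides (the chelated 5-OH needs the strong base) removes the acidic protons and the deactivating phenoxide before the organometallic step; the ketal is stable to base.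

Step 14
Reactants: 19
Product: 20 C1′ tertiary carbinol from 19 (4-hydroxy-4-phenylchroman, C1′ epimers)
Conditions: PhLi, CeCl3 (anhydrous), THF, −78 → −20 °C
Reagents that add atoms: phenyllithium, [Li]c1ccccc1
Why: 1,2-Addition of the organocerium reagent, which is nucleophilic but weakly basic, so addition outruns enolisation at C5 and the E1cB ring opening that would follow; the ketal shields C8 and the carbinol configuration is irrelevant.

Step 15
Reactants: 20
Product: 22 (1S,4S,5R,9R,1′R)-5,7-dihydroxy-4-phenylchroman fused to the cyclononan-8-one (bisphenol ketone), via protected 4-phenylchroman 21 (not isolated)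
Conditions: Et3SiH (10 equiv), CF3CO2H, CH2Cl2, −40 → 0 °C; evaporate; 3 M HCl, MeOH, 50 °C
Reagents that add atoms: water, O
Why: Ionic hydrogenation: the acid ionises the carbinol to a trioxygenated diarylmethyl cation and excess silane traps it before elimination or participation of the 5-OMOM group. Hydride enters from the face of H-5, anti to the pseudo-axial C4 methyl and to C6, so H-1′ ends cis to H-5 and phenyl cis to the C4 methyl. Aqueous acid in methanol then removes both MOM ethers and the dioxolane.

Step 16
Reactants: 22
Product: 23 (1S,4S,5R,9R,1′R)-8-methylidene bisphenol (psidial A lacking both formyl groups)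
Conditions: Ph3PCH3Br, KOtBu (6 equiv each), THF, 0 → 65 °C
Reagents that add atoms: methyltriphenylphosphonium bromide, C[P+](c1ccccc1)(c1ccccc1)c1ccccc1.[Br-]
Why: Wittig methylenation of the hindered C8 ketone with excess ylide, two equivalents of which are consumed by the phenols; C9 already has the thermodynamic trans configuration, so reversible enolisation does no harm.

Step 17
Reactants: 23
Product: 25 psidial A, via bis(iminium) dichloride 24 (not isolated)
Conditions: [Me2N=CHCl]Cl (3 equiv), DMF–MeCN, 0 → 20 °C; then aq. NaOAc, 40 °C
Reagents that add atoms: (chloromethylene)dimethyliminium chloride, C[N+](C)=CCl.[Cl-]; water, O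
Why: Vilsmeier–Haack formylation at both free positions of the phloroglucinol-type ring, which is far more nucleophilic than the 1,1-disubstituted alkene; DMF buffers the HCl released, and mild buffered hydrolysis of the bis-iminium salt gives the dialdehyde.

## Compound list

1 | cyclohex-2-en-1-one | O=C1C=CCCC1 | starting material
2 | isobutylene (2-methylpropene) | C=C(C)C | starting material
3 | (1R,6S)-7,7-dimethylbicyclo[4.2.0]octan-2-one (trans-fused) | O=C1CCC[C@H]2[C@H]1CC2(C)C | intermediate (not isolated)
4 | (1S,6S)-7,7-dimethylbicyclo[4.2.0]octan-2-one (cis-fused) | O=C1CCC[C@H]2[C@@H]1CC2(C)C | intermediate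
5 | (1S,6S)-7,7-dimethyl-2-(trimethylsilyloxy)bicyclo[4.2.0]oct-2-ene | C[Si](C)(C)OC1=CCC[C@H]2[C@@H]1CC2(C)C | intermediate
6 | (1S,2S)-3,3-dimethyl-2-(3-oxopropyl)cyclobutane-1-carboxylic acid | O=CCC[C@H]1[C@@H](C(=O)O)CC1(C)C | intermediate
7 | (1S,2S)-N-methoxy-N,3,3-trimethyl-2-(3-oxopropyl)cyclobutane-1-carboxamide | O=CCC[C@H]1[C@@H](C(=O)N(C)OC)CC1(C)C | intermediate
8 | ethyl 5-{(1S,4S)-4-[methoxy(methyl)carbamoyl]-2,2-dimethylcyclobutyl}-3-oxopentanoate | CCOC(=O)CC(=O)CC[C@H]1[C@@H](C(=O)N(C)OC)CC1(C)C | intermediate
9 | ethyl 5-[(1S,4S)-4-acryloyl-2,2-dimethylcyclobutyl]-3-oxopentanoate | CCOC(=O)CC(=O)CC[C@H]1[C@@H](C(=O)C=C)CC1(C)C | intermediate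
10 | ethyl (1S,9S)-11,11-dimethyl-4,8-dioxobicyclo[7.2.0]undecane-5-carboxylate (C5 epimers) | O=C1CCC(C(=O)OCC)C(=O)CC[C@H]2[C@@H]1CC2(C)C | intermediate
11 | ethyl (1S,9S,4Z)-11,11-dimethyl-8-oxo-4-(trifluoromethylsulfonyloxy)bicyclo[7.2.0]undec-4-ene-5-carboxylate | O=C1CC/C(C(=O)OCC)=C(OS(=O)(=O)C(F)(F)F)\CC[C@H]2[C@@H]1CC2(C)C | intermediate
12 | ethyl (1S,9S,4E)-4,11,11-trimethyl-8-oxobicyclo[7.2.0]undec-4-ene-5-carboxylate (cis-fused) | O=C1CC/C(C(=O)OCC)=C(C)\CC[C@H]2[C@@H]1CC2(C)C | intermediate
13 | ethyl (1S,9R,4E)-4,11,11-trimethyl-8-oxobicyclo[7.2.0]undec-4-ene-5-carboxylate (trans-fused) | O=C1CC/C(C(=O)OCC)=C(C)\CC[C@H]2[C@H]1CC2(C)C | intermediate (not isolated)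
14 | (1S,9R,4E)-4,11,11-trimethyl-8-oxobicyclo[7.2.0]undec-4-ene-5-carboxylic acid (cis ring alkene) | O=C1CC/C(C(=O)O)=C(C)\CC[C@H]2[C@H]1CC2(C)C | intermediate
15 | phloroglucinol (benzene-1,3,5-triol) | Oc1cc(O)cc(O)c1 | starting material
16 | (1S,9R,4E)-4,11,11-trimethyl-5-(2,4,6-trihydroxybenzoyl)bicyclo[7.2.0]undec-4-en-8-one | O=C1CC/C(C(=O)c3c(O)cc(O)cc3O)=C(C)\CC[C@H]2[C@H]1CC2(C)C | intermediate (not isolated)
17 | (1S,4S,5S,9R)-trans-fused 5,7-dihydroxychroman-4-one on the cyclobutane-fused cyclononan-8-one | O=C1CC[C@@H]2C(=O)c3c(O)cc(O)cc3O[C@@]2(C)CC[C@H]2[C@H]1CC2(C)C | intermediate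
18 | C8 ethylene ketal of 17 | C12(OCCO1)CC[C@@H]3C(=O)c4c(O)cc(O)cc4O[C@@]3(C)CC[C@H]3[C@H]2CC3(C)C | intermediate
19 | 5,7-bis(methoxymethyl) ether of 18 | C12(OCCO1)CC[C@@H]3C(=O)c4c(OCOC)cc(OCOC)cc4O[C@@]3(C)CC[C@H]3[C@H]2CC3(C)C | intermediate
20 | C1′ tertiary carbinol from 19 (4-hydroxy-4-phenylchroman; C1′ epimers, centre not specified) | C12(OCCO1)CC[C@@H]3C(O)(c5ccccc5)c4c(OCOC)cc(OCOC)cc4O[C@@]3(C)CC[C@H]3[C@H]2CC3(C)C | intermediate
21 | (1′R)-4-phenylchroman, bis-MOM ether, C8 ethylene ketal | C12(OCCO1)CC[C@@H]3[C@H](c5ccccc5)c4c(OCOC)cc(OCOC)cc4O[C@@]3(C)CC[C@H]3[C@H]2CC3(C)C | intermediate (not isolated)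
22 | (1S,4S,5R,9R,1′R)-5,7-dihydroxy-4-phenylchroman on the cyclononan-8-one (bisphenol ketone) | O=C1CC[C@@H]2[C@H](c3ccccc3)c3c(O)cc(O)cc3O[C@@]2(C)CC[C@H]2[C@H]1CC2(C)C | intermediate
23 | (1S,4S,5R,9R,1′R)-8-methylidene bisphenol | C=C1CC[C@@H]2[C@H](c3ccccc3)c3c(O)cc(O)cc3O[C@@]2(C)CC[C@H]2[C@H]1CC2(C)C | intermediate
24 | bis(N,N-dimethyliminium) dichloride of 25 | C=C1CC[C@@H]2[C@H](c3ccccc3)c3c(O)c(C=[N+](C)C)c(O)c(C=[N+](C)C)c3O[C@@]2(C)CC[C@H]2[C@H]1CC2(C)C.[Cl-].[Cl-] | intermediate (not isolated)
25 | psidial A, (1S,4S,5R,9R,1′R) | C=C1CC[C@@H]2[C@H](c3ccccc3)c3c(O)c(C=O)c(O)c(C=O)c3O[C@@]2(C)CC[C@H]2[C@H]1CC2(C)C | target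

## Step count and least certain steps

Total step count: 17. Longest linear sequence: 17 steps, from 1 to 25 (15 enters at step 11).

**Step 11 (key step).** The most likely failure is that the C4/C5 pair settles as a mixture or as the wrong isomer (cis fusion, or the trans isomer of opposite sense to the cyclobutane). Both centres are under thermodynamic control and nothing but the conformation of the medium ring distinguishes the isomers. A second concern is reversible condensation of 15 at the C8 ketone in the strong acid.

The fallback separates the two bond formations. It sets out from 14, which oxalyl chloride converts into the acid chloride F1. Acylation of excess 15 on oxygen in pyridine gives the 3,5-dihydroxyphenyl ester F2. A Fries rearrangement with BF3·OEt2 then gives 16, this time isolated. Its oxa-Michael closure is run separately under mild base at low temperature, with a quinine-derived thiourea if catalyst control is needed, so that C4 is set kinetically from the resting conformation of the enone. The sequence comes back at 17. Minor isomers can be reopened with base and recycled, since C5 stays epimerisable until step 14.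

**Step 7.** The effective molarity for nine-membered rings is low, so oligomerisation may outrun ring closure. The product is also a 1,5-diketone that can undergo transannular aldol addition (C9 enolate onto the C4 ketone) if left under base.

The fallback closes C7–C8 instead of C5–C6. It sets out from 8, which adds to phenyl vinyl sulfone (catalytic Cs2CO3) to give the sulfone adduct F3. After NaH (β-keto ester enolate) and LiN(iPr)2, the α-sulfonyl carbanion acylates itself on the Weinreb amide and gives the cyclic β-keto sulfone F4. Reductive desulfonylation with SmI2 in THF–MeOH returns the route to 10.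

**Step 15.** Facial selectivity of hydride delivery may be poor or inverted, because a torsional preference for the face bearing the axial methyl competes with the steric argument. The cation may also lose H-5 to a chromene and scramble C5.

The fallback exchanges the roles of hydrogen and phenyl. It sets out from 18, which NaBH4 reduces to the chroman-4-ol F5. Excess PhMgBr in THF–toluene at 70 °C converts its magnesium salt into the ortho-quinone methide, and the Grignard reagent adds to C1′ to give the 4-phenylchroman ketal F6. Phenyl takes the face that hydride takes in step 15, so the C1′ epimer obtained is the opposite one, which is the correct one if step 15 fails in this way; no cation is involved. Aqueous HCl in THF removes the ketal and the route is rejoined at 22.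

**Step 17.** HCl released during the formylation may isomerise or hydrochlorinate the exocyclic alkene, or set off a cyclobutylcarbinyl rearrangement, and the second formylation is slower than the first.

The fallback formylates before the alkene exists. It sets out from 22, which is diformylated (Cl2CHOCH3, TiCl4, CH2Cl2, −20 °C) to the dialdehyde ketone F7. Condensation with butan-1-amine masks both aldehydes as the bis-salicylaldimine F8, which is inert to ylides. Wittig methylenation as in step 16 gives the methylidene bis-imine F9, and aqueous acetic acid in THF releases 25.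

**Step 1.** The enantiomeric purity may be insufficient, or conversion may be low at the catalyst loading required.

The fallback is resolution. It sets out from 1 and 2, which are irradiated without the Lewis acid; this gives 4 together with its enantiomer F10 as the racemate. Ketalisation with (2R,3R)-butane-2,3-diol (p-TsOH, benzene) gives the butanediol ketal F11 derived from 4 and the diastereomeric butanediol ketal F12 derived from F10, which are separated. Hydrolysis of the ketal F11 with aqueous HCl in acetone returns enantiopure 4.

## Further compounds

F1 | step 11 | (1S,9R,4E)-4,11,11-trimethyl-8-oxobicyclo[7.2.0]undec-4-ene-5-carbonyl chloride | O=C1CC/C(C(=O)Cl)=C(C)\CC[C@H]2[C@H]1CC2(C)C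
F2 | step 11 | 3,5-dihydroxyphenyl (1S,9R,4E)-4,11,11-trimethyl-8-oxobicyclo[7.2.0]undec-4-ene-5-carboxylate | O=C1CC/C(C(=O)Oc3cc(O)cc(O)c3)=C(C)\CC[C@H]2[C@H]1CC2(C)C
F3 | step 7 | ethyl 5-{(1S,4S)-4-[methoxy(methyl)carbamoyl]-2,2-dimethylcyclobutyl}-3-oxo-2-[2-(phenylsulfonyl)ethyl]pentanoate | CCOC(=O)C(CCS(=O)(=O)c1ccccc1)C(=O)CC[C@H]1[C@@H](C(=O)N(C)OC)CC1(C)C
F4 | step 7 | ethyl (1S,9S)-11,11-dimethyl-4,8-dioxo-7-(phenylsulfonyl)bicyclo[7.2.0]undecane-5-carboxylate | O=C1C(S(=O)(=O)c3ccccc3)CC(C(=O)OCC)C(=O)CC[C@H]2[C@@H]1CC2(C)C
F5 | step 15 | chroman-4-ol from 18 (C1′ carbinol, C8 ethylene ketal, free phenols) | C12(OCCO1)CC[C@@H]3C(O)c4c(O)cc(O)cc4O[C@@]3(C)CC[C@H]3[C@H]2CC3(C)C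
F6 | step 15 | C8 ethylene ketal of 22 | C12(OCCO1)CC[C@@H]3[C@H](c5ccccc5)c4c(O)cc(O)cc4O[C@@]3(C)CC[C@H]3[C@H]2CC3(C)C
F7 | step 17 | 8-oxo analogue of 25 (diformyl bisphenol ketone) | O=C1CC[C@@H]2[C@H](c3ccccc3)c3c(O)c(C=O)c(O)c(C=O)c3O[C@@]2(C)CC[C@H]2[C@H]1CC2(C)C
F8 | step 17 | bis(N-butylimine) of F7 | O=C1CC[C@@H]2[C@H](c3ccccc3)c3c(O)c(/C=N/CCCC)c(O)c(/C=N/CCCC)c3O[C@@]2(C)CC[C@H]2[C@H]1CC2(C)C
F9 | step 17 | bis(N-butylimine) of 25 | C=C1CC[C@@H]2[C@H](c3ccccc3)c3c(O)c(/C=N/CCCC)c(O)c(/C=N/CCCC)c3O[C@@]2(C)CC[C@H]2[C@H]1CC2(C)C
F10 | step 1 | (1R,6R)-7,7-dimethylbicyclo[4.2.0]octan-2-one (enantiomer of 4) | O=C1CCC[C@@H]2[C@H]1CC2(C)C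
F11 | step 1 | (2R,3R)-butane-2,3-diyl ketal of 4 | C[C@H]1OC2(CCC[C@H]3[C@@H]2CC3(C)C)O[C@@H]1C
F12 | step 1 | (2R,3R)-butane-2,3-diyl ketal of F10 | C[C@H]1OC2(CCC[C@@H]3[C@H]2CC3(C)C)O[C@@H]1C
A1 | alternative 1 | chroman (TBS ether arm, bis-pivalate) carrying the (alkylidene)cyclobutane trifluoroethyl enoate | CC(C)(C)[Si](C)(C)OCC[C@@H]1[C@H](c2ccccc2)c2c(OC(=O)C(C)(C)C)cc(OC(=O)C(C)(C)C)cc2O[C@@]1(C)CC[C@H]1/C(=C/C(=O)OCC(F)(F)F)CC1(C)C
A2 | alternative 2 | 2-homoprenyl-2-methyl-5,7-bis(methoxymethoxy)chroman-4-one with the C6–C7 methyl ester arm on C5 | COC(=O)C[C@@H]1C(=O)c2c(OCOC)cc(OCOC)cc2O[C@@]1(C)CCC=C(C)C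
A3 | alternative 2 | (S)-linalool | O[C@@](C=C)(C)CCC=C(C)C
A4 | alternative 3 | 5,7-bis(methoxymethyl) ether of 17 | O=C1CC[C@@H]2C(=O)c3c(OCOC)cc(OCOC)cc3O[C@@]2(C)CC[C@H]2[C@H]1CC2(C)C
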